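**Retrosynthetic overview**

1. Numbering: ring A = aromatic C4a, C5–C8, C8a; ring B = C1–C4; side chain = C11 (methine), C12 (CH2OAc), C13–C17. The end game is C7–CO2H by methoxy-directed lithiation/CO2, the C12 acetate, then BBr3 to free the C5/C6 catechol and C17–OH.
2. Ring B is closed at C3–C4 by copper hydride hydroalkylation of a C4a vinyl group onto a C3 bromide, which sets C4. A Wittig reaction at C14=C15 adds C15–C17, with C16 from the Roche ester.
3. Feature used: C1 (benzylic carbon of ring B) and C11 (side-chain methine) are vicinal stereocentres that each carry a two-carbon arm (C2–C3 and C13–C14), and C11 also carries C12 at acyl level. Tying C3 to C14 gives a cyclohexene that is the Diels–Alder adduct of an (E)-3-arylacryloyl imide (C1=C11, C12=O) and a 2-silyloxybutadiene (C2, C3, C14, C13).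
4. Ozonolysis of the C3=C14 silyl enol ether opens that ring again into a C3 acid and a C14 aldehyde, so the two arms differ in oxidation level from the start.
5. Ring order: ring A bought, temporary cyclohexene (step 4), cleaved (step 7), ring B (step 17).

Key step: step 4

Remark (assumption on the chemistry): in step 17 the (R) antipode of the bisphosphine is taken to deliver 4R; the step is under catalyst control, so the (S) antipode is used instead if the first run shows the 4S epimer.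

**Route**

Step 1
Reactants: 1 2-bromo-3,4-dimethoxybenzaldehyde
Product: 3 (E)-3-(2-bromo-3,4-dimethoxyphenyl)prop-2-enoic acid, via arylidenemalonic acid 2 (not isolated)
Conditions: malonic acid (1.5 equiv), pyridine, piperidine (cat.), 100 °C
Reagents that add atoms: malonic acid, OC(=O)CC(=O)O
Why: Knoevenagel–Doebner condensation gives the arylidenemalonic acid, which loses CO2 in hot pyridine to the thermodynamically favoured (E)-cinnamic acid.

Step 2
Reactants: 3 (E)-3-(2-bromo-3,4-dimethoxyphenyl)prop-2-enoic acid; 4 (S)-4-benzyloxazolidin-2-one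
Product: 6 (S)-4-benzyl-3-[(E)-3-(2-bromo-3,4-dimethoxyphenyl)prop-2-enoyl]oxazolidin-2-one, via mixed pivalic anhydride 5 (not isolated)
Conditions: PivCl, Et3N, THF, −20 °C; then LiCl, 4, −20 °C → rt
Reagents that add atoms: none
Why: Mixed-anhydride N-acylation is standard for enoyl imides; the LiCl-activated oxazolidinone attacks the less hindered cinnamoyl carbonyl and the E alkene is not touched.

Step 3
Reactants: 7 methyl vinyl ketone
Product: 8 2-(triisopropylsilyloxy)buta-1,3-diene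
Conditions: TIPSOTf, Et3N, Et2O, 0 °C → rt
Reagents that add atoms: triisopropylsilyl trifluoromethanesulfonate, CC(C)[Si](C(C)C)(C(C)C)OS(=O)(=O)C(F)(F)F
Why: O-silylation of the enone by soft enolisation (silyl triflate, amine base) gives the cross-conjugated 2-silyloxydiene, and the bulky silyl group is chosen so that the diene withstands the Lewis acid of step 4.

Step 4
Reactants: 6 (S)-4-benzyl-3-[(E)-3-(2-bromo-3,4-dimethoxyphenyl)prop-2-enoyl]oxazolidin-2-one; 8 2-(triisopropylsilyloxy)buta-1,3-diene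
Product: 9 (S)-4-benzyl-3-{[(1S,6S)-6-(2-bromo-3,4-dimethoxyphenyl)-4-(triisopropylsilyloxy)cyclohex-3-en-1-yl]carbonyl}oxazolidin-2-one
Conditions: Et2AlCl (1.5 equiv), 8 (3 equiv), CH2Cl2, −78 → −20 °C
Reagents that add atoms: none
Why: Excess Et2AlCl turns the imide into the cationic bidentate chelate [imide·AlEt2]+, which holds the two carbonyls syn and the enoyl unit s-cis and makes the alkene electron-poor enough for a normal-demand [4+2] cycloaddition (asynchronous, possibly through a Mukaiyama–Michael stage that closes to the same ring); the closest known reaction type is the Et2AlCl-promoted Diels–Alder reaction of N-enoyl oxazolidinones with acyclic dienes. The one ring formed, the cyclohexene C1–C2–C3=C14–C13–C11, closes by six-membered [4+2] cycloaddition in which the bonds C1–C2 and C11–C13 are made. C1 is set by the auxiliary: the benzyl group of the (S)-oxazolidinone covers one face of the chelated enoyl unit, so the diene adds to the opposite face, which gives 1S. C11 is set by suprafacial addition to the (E) alkene, which places aryl and acyl trans (11S). The step needs face selectivity and regioselectivity only, because the diene termini are unsubstituted and endo/exo has no consequence; the regiochemistry is secured by the diene, whose nucleophilic CH2 next to the silyloxy carbon bonds to the aryl-bearing β-carbon, so that C3–OTIPS ends para to the acyl group and the enol ether lies at C3=C14.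

Step 5
Reactants: 9 (S)-4-benzyl-3-{[(1S,6S)-6-(2-bromo-3,4-dimethoxyphenyl)-4-(triisopropylsilyloxy)cyclohex-3-en-1-yl]carbonyl}oxazolidin-2-one
Product: 10 [(1S,6S)-6-(2-bromo-3,4-dimethoxyphenyl)-4-(triisopropylsilyloxy)cyclohex-3-en-1-yl]methanol
Conditions: LiBH4, MeOH (1.1 equiv), THF, 0 °C
Reagents that add atoms: none
Why: Reductive cleavage of the N-acyl oxazolidinone by LiBH4 occurs at the exocyclic carbonyl and frees C12 as the primary alcohol, while the silyl enol ether, the aryl bromide and both stereocentres are untouched; removing the auxiliary here takes away the acidic C11–H before any basic step.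

Step 6
Reactants: 10 [(1S,6S)-6-(2-bromo-3,4-dimethoxyphenyl)-4-(triisopropylsilyloxy)cyclohex-3-en-1-yl]methanol
Product: 11 tert-butyl{[(1S,6S)-6-(2-bromo-3,4-dimethoxyphenyl)-4-(triisopropylsilyloxy)cyclohex-3-en-1-yl]methoxy}dimethylsilane
Conditions: TBSCl, imidazole, DMF, rt
Reagents that add atoms: tert-butyldimethylsilyl chloride, CC(C)(C)[Si](C)(C)Cl
Why: Standard silylation of a primary alcohol under conditions too mild to hydrolyse the triisopropylsilyl enol ether; the ether blocks lactol and lactone formation after the ring is cut.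

Step 7
Reactants: 11 tert-butyl{[(1S,6S)-6-(2-bromo-3,4-dimethoxyphenyl)-4-(triisopropylsilyloxy)cyclohex-3-en-1-yl]methoxy}dimethylsilane
Product: 13 (3S,4S)-3-(2-bromo-3,4-dimethoxyphenyl)-4-[(tert-butyldimethylsilyloxy)methyl]-6-oxohexanoic acid, via triisopropylsilyl ester aldehyde 12 (not isolated)
Conditions: O3, CH2Cl2/MeOH (9:1), NaHCO3, Sudan Red 7B, −78 °C; Me2S, → rt; then AcOH/THF/H2O, rt
Reagents that add atoms: ozone, [O-][O+]=O
Why: Ozonolysis of a silyl enol ether, which reacts with ozone far faster than the bromo-dimethoxyarene, cuts C3=C14 so that the silyloxy carbon C3 leaves as the silyl ester (hydrolysed to the acid on work-up) and C14 as the aldehyde after Me2S reduction, without touching C1 or C11.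

Step 8
Reactants: 14 methyl (R)-3-hydroxy-2-methylpropanoate
Product: 15 methyl (R)-3-(tert-butoxy)-2-methylpropanoate
Conditions: isobutene, H2SO4 (cat.), CH2Cl2, rt (sealed vessel)
Reagents that add atoms: 2-methylpropene, CC(C)=C
Why: Acid-catalysed addition of the primary alcohol to isobutene gives the tert-butyl ether, a group that survives bases, hydrides, organolithiums and fluoride and falls in the final BBr3 step; the stereocentre is not involved.

Step 9
Reactants: 15 methyl (R)-3-(tert-butoxy)-2-methylpropanoate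
Product: 16 (S)-3-(tert-butoxy)-2-methylpropan-1-ol
Conditions: LiAlH4, Et2O, 0 °C
Reagents that add atoms: none
Why: LiAlH4 reduction of the ester to the primary alcohol; the descriptor changes from R to S only because the CIP priorities change.

Step 10
Reactants: 16 (S)-3-(tert-butoxy)-2-methylpropan-1-ol
Product: 17 (R)-1-(tert-butoxy)-3-iodo-2-methylpropane
Conditions: PPh3, iodine, imidazole, CH2Cl2, 0 °C → rt
Reagents that add atoms: iodine, [I][I]
Why: Appel-type iodination of the primary alcohol by SN2 displacement at CH2, buffered by imidazole so that the tert-butyl ether is safe.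

Step 11
Reactants: 17 (R)-1-(tert-butoxy)-3-iodo-2-methylpropane
Product: 18 [(2R)-3-(tert-butoxy)-2-methylpropyl]triphenylphosphonium iodide
Conditions: PPh3, i-Pr2NEt (cat.), MeCN, reflux
Reagents that add atoms: triphenylphosphine, c1ccc(cc1)P(c1ccccc1)c1ccccc1
Why: Quaternisation of PPh3 by the primary iodide (SN2) gives the phosphonium salt whose CH2–P carbon becomes C15.

Step 12
Reactants: 13 (3S,4S)-3-(2-bromo-3,4-dimethoxyphenyl)-4-[(tert-butyldimethylsilyloxy)methyl]-6-oxohexanoic acid; 18 [(2R)-3-(tert-butoxy)-2-methylpropyl]triphenylphosphonium iodide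
Product: 20 (3S,4S,6Z,8S)-3-(2-bromo-3,4-dimethoxyphenyl)-9-(tert-butoxy)-4-[(tert-butyldimethylsilyloxy)methyl]-8-methylnon-6-enoic acid, via phosphonium ylide 19 (not isolated)
Conditions: 18 (2.4 equiv), NaN(SiMe3)2 (2.3 equiv), THF, −78 → 0 °C; then 13, −78 °C → rt; aqueous acid work-up
Reagents that add atoms: none
Why: Wittig olefination with the non-stabilised ylide joins C15 to C14; the first equivalent of ylide only deprotonates the acid, the aldehyde has no epimerisable centre next to it (C11 is β), and the alkene geometry is of no consequence because the alkene is reduced next.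

Step 13
Reactants: 20 (3S,4S,6Z,8S)-3-(2-bromo-3,4-dimethoxyphenyl)-9-(tert-butoxy)-4-[(tert-butyldimethylsilyloxy)methyl]-8-methylnon-6-enoic acid
Product: 21 (3S,4S,8S)-3-(2-bromo-3,4-dimethoxyphenyl)-9-(tert-butoxy)-4-[(tert-butyldimethylsilyloxy)methyl]-8-methylnonanoic acid
Conditions: 2-nitrobenzenesulfonohydrazide (excess), Et3N, CH2Cl2, rt
Reagents that add atoms: none
Why: Diimide reduction: diimide made from the sulfonyl hydrazide transfers H2 to the disubstituted alkene in a concerted syn fashion, without hydrogenolysis of the aryl bromide and without double-bond migration, so the allylic centre C16 keeps its configuration.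

Step 14
Reactants: 21 (3S,4S,8S)-3-(2-bromo-3,4-dimethoxyphenyl)-9-(tert-butoxy)-4-[(tert-butyldimethylsilyloxy)methyl]-8-methylnonanoic acid
Product: 22 (3S,4S,8S)-3-(2-bromo-3,4-dimethoxyphenyl)-9-(tert-butoxy)-4-[(tert-butyldimethylsilyloxy)methyl]-8-methylnonan-1-ol
Conditions: BH3·THF, THF, 0 °C → rt; MeOH quench
Reagents that add atoms: none
Why: Borane reduction of a carboxylic acid through acyloxyboranes is much faster than reaction with any other group present (aryl bromide, silyl and alkyl ethers) and gives the C3 primary alcohol.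

Step 15
Reactants: 22 (3S,4S,8S)-3-(2-bromo-3,4-dimethoxyphenyl)-9-(tert-butoxy)-4-[(tert-butyldimethylsilyloxy)methyl]-8-methylnonan-1-ol
Product: 23 (3S,4S,8S)-9-(tert-butoxy)-4-[(tert-butyldimethylsilyloxy)methyl]-3-(2-ethenyl-3,4-dimethoxyphenyl)-8-methylnonan-1-ol
Conditions: vinylboronic acid pinacol ester, Pd(OAc)2 (5 mol%), 2-dicyclohexylphosphino-2',6'-dimethoxybiphenyl (10 mol%), K3PO4, toluene/H2O, 90 °C
Reagents that add atoms: 4,4,5,5-tetramethyl-2-vinyl-1,3,2-dioxaborolane, C=CB1OC(C)(C)C(C)(C)O1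
Why: Suzuki–Miyaura coupling of the doubly ortho-substituted aryl bromide, for which the bulky electron-rich biarylphosphine is chosen; the free primary alcohol is tolerated and the vinyl group brings in C4 and its methyl carbon.

Step 16
Reactants: 23 (3S,4S,8S)-9-(tert-butoxy)-4-[(tert-butyldimethylsilyloxy)methyl]-3-(2-ethenyl-3,4-dimethoxyphenyl)-8-methylnonan-1-ol
Product: 24 (3S,4S,8S)-1-bromo-9-(tert-butoxy)-4-[(tert-butyldimethylsilyloxy)methyl]-3-(2-ethenyl-3,4-dimethoxyphenyl)-8-methylnonane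
Conditions: CBr4, PPh3, CH2Cl2, 0 °C
Reagents that add atoms: carbon tetrabromide, BrC(Br)(Br)Br
Why: Appel bromination turns the C3 primary alcohol into the bromide by SN2 displacement of the oxyphosphonium ion under neutral conditions that leave the styrene and both ethers alone.

Step 17
Reactants: 24 (3S,4S,8S)-1-bromo-9-(tert-butoxy)-4-[(tert-butyldimethylsilyloxy)methyl]-3-(2-ethenyl-3,4-dimethoxyphenyl)-8-methylnonane
Product: 25 tert-butyl{[(2S,6S)-7-(tert-butoxy)-2-[(1S,4R)-5,6-dimethoxy-4-methyl-1,2,3,4-tetrahydronaphthalen-1-yl]-6-methylheptyl]oxy}dimethylsilane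
Conditions: Cu(OAc)2 (5 mol%), (R)-5,5'-bis[bis(3,5-di-tert-butyl-4-methoxyphenyl)phosphino]-4,4'-bi-1,3-benzodioxole ((R)-DTBM-SEGPHOS, 5.5 mol%), (MeO)2MeSiH, LiOMe, THF, rt → 40 °C
Reagents that add atoms: none
Why: Copper hydride-catalysed intramolecular hydroalkylation of a bromide-tethered styrene: the ligated copper hydride adds across the vinyl group with copper at the benzylic carbon C4 (enantio-determining, ligand-controlled), and this benzylic copper species alkylates the C3 bromide in a six-membered ring closure that forms C3–C4 and ring B and sets 4R (methyl trans to the C1 substituent) independently of the remote C1 centre.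

Step 18
Reactants: 25 tert-butyl{[(2S,6S)-7-(tert-butoxy)-2-[(1S,4R)-5,6-dimethoxy-4-methyl-1,2,3,4-tetrahydronaphthalen-1-yl]-6-methylheptyl]oxy}dimethylsilane
Product: 27 (5R,8S)-8-[(2S,6S)-7-(tert-butoxy)-1-(tert-butyldimethylsilyloxy)-6-methylheptan-2-yl]-3,4-dimethoxy-5-methyl-5,6,7,8-tetrahydronaphthalene-2-carboxylic acid, via C7 aryllithium 26 (not isolated)
Conditions: n-BuLi, TMEDA, Et2O, 0 °C → rt; CO2, −78 °C → rt; cold 1 M HCl
Reagents that add atoms: carbon dioxide, O=C=O
Why: Directed ortho-metalation: C7–H is the only aromatic hydrogen ortho to a methoxy group (C8–H has none), so n-BuLi/TMEDA lithiates there and CO2 gives the C7 acid, the silyl and tert-butyl ethers being stable to the base.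

Step 19
Reactants: 27 (5R,8S)-8-[(2S,6S)-7-(tert-butoxy)-1-(tert-butyldimethylsilyloxy)-6-methylheptan-2-yl]-3,4-dimethoxy-5-methyl-5,6,7,8-tetrahydronaphthalene-2-carboxylic acid
Product: 28 (5R,8S)-8-[(2S,6S)-7-(tert-butoxy)-1-hydroxy-6-methylheptan-2-yl]-3,4-dimethoxy-5-methyl-5,6,7,8-tetrahydronaphthalene-2-carboxylic acid
Conditions: HF·pyridine, pyridine/THF, 0 °C → rt
Reagents that add atoms: none
Why: Fluoride-driven desilylation cleaves the primary silyl ether while the tert-butyl ether, the aryl methyl ethers and the acid are inert, so only C12–OH is set free.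

Step 20
Reactants: 28 (5R,8S)-8-[(2S,6S)-7-(tert-butoxy)-1-hydroxy-6-methylheptan-2-yl]-3,4-dimethoxy-5-methyl-5,6,7,8-tetrahydronaphthalene-2-carboxylic acid
Product: 30 (5R,8S)-8-[(2S,6S)-1-acetoxy-7-(tert-butoxy)-6-methylheptan-2-yl]-3,4-dimethoxy-5-methyl-5,6,7,8-tetrahydronaphthalene-2-carboxylic acid, via mixed acetic anhydride 29 (not isolated)
Conditions: Ac2O, pyridine, 4-(dimethylamino)pyridine (cat.), CH2Cl2, 0 °C → rt; then aq. NaHCO3/THF, rt
Reagents that add atoms: acetic anhydride, CC(=O)OC(C)=O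
Why: Acylation of the only free alcohol; the aryl acid is acetylated too, to the mixed anhydride, which the bicarbonate treatment hydrolyses at its acetyl carbonyl back to the acid.

Step 21
Reactants: 30 (5R,8S)-8-[(2S,6S)-1-acetoxy-7-(tert-butoxy)-6-methylheptan-2-yl]-3,4-dimethoxy-5-methyl-5,6,7,8-tetrahydronaphthalene-2-carboxylic acid
Product: 31 (5R,8S)-8-[(2S,6S)-1-acetoxy-7-hydroxy-6-methylheptan-2-yl]-3,4-dihydroxy-5-methyl-5,6,7,8-tetrahydronaphthalene-2-carboxylic acid (CNP0191669.1)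
Conditions: BBr3 (6 equiv), CH2Cl2, −78 → 0 °C; ice/H2O
Reagents that add atoms: none
Why: Lewis-acid ether cleavage: BBr3 removes the two aryl methyl groups (the C6 one helped by the neighbouring acid) and, through the tert-butyl cation, the tert-butyl ether, while a primary acetate should survive at or below 0 °C; hydrolysis of the borates on work-up frees the catechol and C17–OH.

**Compound list**

1 | 2-bromo-3,4-dimethoxybenzaldehyde | COc1ccc(C=O)c(Br)c1OC | starting material
2 | 2-[(2-bromo-3,4-dimethoxyphenyl)methylidene]propanedioic acid | OC(=O)C(=Cc1ccc(OC)c(OC)c1Br)C(=O)O | intermediate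
3 | (E)-3-(2-bromo-3,4-dimethoxyphenyl)prop-2-enoic acid | OC(=O)/C=C/c1ccc(OC)c(OC)c1Br | intermediate
4 | (S)-4-benzyloxazolidin-2-one | O=C1N[C@@H](Cc2ccccc2)CO1 | starting material
5 | (E)-3-(2-bromo-3,4-dimethoxyphenyl)prop-2-enoic pivalic anhydride | CC(C)(C)C(=O)OC(=O)/C=C/c1ccc(OC)c(OC)c1Br | intermediate
6 | (S)-4-benzyl-3-[(E)-3-(2-bromo-3,4-dimethoxyphenyl)prop-2-enoyl]oxazolidin-2-one | O=C(/C=C/c1ccc(OC)c(OC)c1Br)N1[C@@H](Cc2ccccc2)COC1=O | intermediate
7 | methyl vinyl ketone (but-3-en-2-one) | CC(=O)C=C | starting material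
8 | 2-(triisopropylsilyloxy)buta-1,3-diene | C=CC(=C)O[Si](C(C)C)(C(C)C)C(C)C | intermediate
9 | (S)-4-benzyl-3-{[(1S,6S)-6-(2-bromo-3,4-dimethoxyphenyl)-4-(triisopropylsilyloxy)cyclohex-3-en-1-yl]carbonyl}oxazolidin-2-one | O=C(N1[C@@H](Cc2ccccc2)COC1=O)[C@H]1CC=C(O[Si](C(C)C)(C(C)C)C(C)C)C[C@@H]1c1ccc(OC)c(OC)c1Br | intermediate
10 | [(1S,6S)-6-(2-bromo-3,4-dimethoxyphenyl)-4-(triisopropylsilyloxy)cyclohex-3-en-1-yl]methanol | OC[C@H]1CC=C(O[Si](C(C)C)(C(C)C)C(C)C)C[C@@H]1c1ccc(OC)c(OC)c1Br | intermediate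
11 | tert-butyl{[(1S,6S)-6-(2-bromo-3,4-dimethoxyphenyl)-4-(triisopropylsilyloxy)cyclohex-3-en-1-yl]methoxy}dimethylsilane | CC(C)(C)[Si](C)(C)OC[C@H]1CC=C(O[Si](C(C)C)(C(C)C)C(C)C)C[C@@H]1c1ccc(OC)c(OC)c1Br | intermediate
12 | triisopropylsilyl (3S,4S)-3-(2-bromo-3,4-dimethoxyphenyl)-4-[(tert-butyldimethylsilyloxy)methyl]-6-oxohexanoate | CC(C)[Si](C(C)C)(C(C)C)OC(=O)C[C@H](c1ccc(OC)c(OC)c1Br)[C@@H](CO[Si](C)(C)C(C)(C)C)CC=O | intermediate
13 | (3S,4S)-3-(2-bromo-3,4-dimethoxyphenyl)-4-[(tert-butyldimethylsilyloxy)methyl]-6-oxohexanoic acid | OC(=O)C[C@H](c1ccc(OC)c(OC)c1Br)[C@@H](CO[Si](C)(C)C(C)(C)C)CC=O | intermediate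
14 | methyl (R)-3-hydroxy-2-methylpropanoate | COC(=O)[C@H](C)CO | starting material
15 | methyl (R)-3-(tert-butoxy)-2-methylpropanoate | COC(=O)[C@H](C)COC(C)(C)C | intermediate
16 | (S)-3-(tert-butoxy)-2-methylpropan-1-ol | OC[C@H](C)COC(C)(C)C | intermediate
17 | (R)-1-(tert-butoxy)-3-iodo-2-methylpropane | IC[C@H](C)COC(C)(C)C | intermediate
18 | [(2R)-3-(tert-butoxy)-2-methylpropyl]triphenylphosphonium iodide | C([C@H](C)COC(C)(C)C)[P+](c1ccccc1)(c1ccccc1)c1ccccc1.[I-] | intermediate
19 | [(2R)-3-(tert-butoxy)-2-methylpropylidene]triphenylphosphorane | CC(C)(C)OC[C@@H](C)C=P(c1ccccc1)(c1ccccc1)c1ccccc1 | intermediate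
20 | (3S,4S,6Z,8S)-3-(2-bromo-3,4-dimethoxyphenyl)-9-(tert-butoxy)-4-[(tert-butyldimethylsilyloxy)methyl]-8-methylnon-6-enoic acid | OC(=O)C[C@H](c1ccc(OC)c(OC)c1Br)[C@@H](CO[Si](C)(C)C(C)(C)C)C/C=C\[C@H](C)COC(C)(C)C | intermediate
21 | (3S,4S,8S)-3-(2-bromo-3,4-dimethoxyphenyl)-9-(tert-butoxy)-4-[(tert-butyldimethylsilyloxy)methyl]-8-methylnonanoic acid | OC(=O)C[C@H](c1ccc(OC)c(OC)c1Br)[C@@H](CO[Si](C)(C)C(C)(C)C)CCC[C@H](C)COC(C)(C)C | intermediate
22 | (3S,4S,8S)-3-(2-bromo-3,4-dimethoxyphenyl)-9-(tert-butoxy)-4-[(tert-butyldimethylsilyloxy)methyl]-8-methylnonan-1-ol | OCC[C@H](c1ccc(OC)c(OC)c1Br)[C@@H](CO[Si](C)(C)C(C)(C)C)CCC[C@H](C)COC(C)(C)C | intermediate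
23 | (3S,4S,8S)-9-(tert-butoxy)-4-[(tert-butyldimethylsilyloxy)methyl]-3-(2-ethenyl-3,4-dimethoxyphenyl)-8-methylnonan-1-ol | OCC[C@H](c1ccc(OC)c(OC)c1C=C)[C@@H](CO[Si](C)(C)C(C)(C)C)CCC[C@H](C)COC(C)(C)C | intermediate
24 | (3S,4S,8S)-1-bromo-9-(tert-butoxy)-4-[(tert-butyldimethylsilyloxy)methyl]-3-(2-ethenyl-3,4-dimethoxyphenyl)-8-methylnonane | BrCC[C@H](c1ccc(OC)c(OC)c1C=C)[C@@H](CO[Si](C)(C)C(C)(C)C)CCC[C@H](C)COC(C)(C)C | intermediate
25 | tert-butyl{[(2S,6S)-7-(tert-butoxy)-2-[(1S,4R)-5,6-dimethoxy-4-methyl-1,2,3,4-tetrahydronaphthalen-1-yl]-6-methylheptyl]oxy}dimethylsilane | CC(C)(C)[Si](C)(C)OC[C@@H](CCC[C@H](C)COC(C)(C)C)[C@@H]1CC[C@@H](C)c2c1ccc(OC)c2OC | intermediate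
26 | 7-lithio derivative of 25 (lithium on the aromatic carbon C7, ortho to the C6 methoxy group) | CC(C)(C)[Si](C)(C)OC[C@@H](CCC[C@H](C)COC(C)(C)C)[C@@H]1CC[C@@H](C)c2c1cc([Li])c(OC)c2OC | intermediate
27 | (5R,8S)-8-[(2S,6S)-7-(tert-butoxy)-1-(tert-butyldimethylsilyloxy)-6-methylheptan-2-yl]-3,4-dimethoxy-5-methyl-5,6,7,8-tetrahydronaphthalene-2-carboxylic acid | CC(C)(C)[Si](C)(C)OC[C@@H](CCC[C@H](C)COC(C)(C)C)[C@@H]1CC[C@@H](C)c2c1cc(C(=O)O)c(OC)c2OC | intermediate
28 | (5R,8S)-8-[(2S,6S)-7-(tert-butoxy)-1-hydroxy-6-methylheptan-2-yl]-3,4-dimethoxy-5-methyl-5,6,7,8-tetrahydronaphthalene-2-carboxylic acid | OC[C@@H](CCC[C@H](C)COC(C)(C)C)[C@@H]1CC[C@@H](C)c2c1cc(C(=O)O)c(OC)c2OC | intermediate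
29 | acetic (5R,8S)-8-[(2S,6S)-1-acetoxy-7-(tert-butoxy)-6-methylheptan-2-yl]-3,4-dimethoxy-5-methyl-5,6,7,8-tetrahydronaphthalene-2-carboxylic anhydride | CC(=O)OC[C@@H](CCC[C@H](C)COC(C)(C)C)[C@@H]1CC[C@@H](C)c2c1cc(C(=O)OC(C)=O)c(OC)c2OC | intermediate
30 | (5R,8S)-8-[(2S,6S)-1-acetoxy-7-(tert-butoxy)-6-methylheptan-2-yl]-3,4-dimethoxy-5-methyl-5,6,7,8-tetrahydronaphthalene-2-carboxylic acid | CC(=O)OC[C@@H](CCC[C@H](C)COC(C)(C)C)[C@@H]1CC[C@@H](C)c2c1cc(C(=O)O)c(OC)c2OC | intermediate
31 | (5R,8S)-8-[(2S,6S)-1-acetoxy-7-hydroxy-6-methylheptan-2-yl]-3,4-dihydroxy-5-methyl-5,6,7,8-tetrahydronaphthalene-2-carboxylic acid | CC(=O)OC[C@@H](CCC[C@H](C)CO)[C@@H]1CC[C@@H](C)c2c1cc(C(=O)O)c(O)c2O | target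

**Step count**

Total: 21 steps. Longest linear sequence: 16 steps (from 1 through steps 1, 2, 4–7 and 12–21).

**Steps most likely to fail**

Step 4 (Diels–Alder). The β-aryl enoyl imide is a slow dienophile, so Lewis-acid-induced desilylation and oligomerisation of the diene may outrun ring formation, and warming to force conversion may erode the face selectivity. The fallback moves control from the auxiliary to a catalyst and uses a more reactive dienophile. It sets out from 1 and 8 and returns at 10. Wittig reaction of 1 with (triphenylphosphoranylidene)acetaldehyde (toluene, 80 °C) should give (E)-3-(2-bromo-3,4-dimethoxyphenyl)prop-2-enal F1. Cycloaddition of this enal with 8 is run in CH2Cl2 at −78 °C under a proline-derived oxazaborolidinium catalyst: 3,3-diphenyl-1-(2-methylphenyl)tetrahydro-1H,3H-pyrrolo[1,2-c][1,3,2]oxazaborole protonated by HN(SO2CF3)2, in the antipode that sends the diene to the same alkene face as in step 4. It should give (1S,6S)-6-(2-bromo-3,4-dimethoxyphenyl)-4-(triisopropylsilyloxy)cyclohex-3-ene-1-carbaldehyde F2, in which the trans arrangement is also the thermodynamic one. Reduction with NaBH4 in THF/MeOH at −20 °C gives 10.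

Step 17 (copper hydride ring closure). The vinyl group sits between two ortho substituents and is twisted out of conjugation, so hydrocupration may be slow and plain reduction of the alkene or of the C–Br bond may compete. Copper may also be delivered to the wrong face, or the ligand may be mismatched with the C1 centre, giving the 4S epimer. The fallback closes ring B as an alkene and sets C4 by hydrogenation. It sets out from 23 and returns at 25. Tsuji–Wacker oxidation of the vinyl group (PdCl2, CuCl, O2, DMF/H2O) should give (3S,4S,8S)-3-(2-acetyl-3,4-dimethoxyphenyl)-9-(tert-butoxy)-4-[(tert-butyldimethylsilyloxy)methyl]-8-methylnonan-1-ol F3. Dess–Martin oxidation gives (3S,4S,8S)-3-(2-acetyl-3,4-dimethoxyphenyl)-9-(tert-butoxy)-4-[(tert-butyldimethylsilyloxy)methyl]-8-methylnonanal F4. Intramolecular McMurry coupling (TiCl3, Zn–Cu couple, DME, reflux, high dilution) joins C3 to C4 and gives tert-butyl{[(2S,6S)-7-(tert-butoxy)-2-[(1S)-5,6-dimethoxy-4-methyl-1,2-dihydronaphthalen-1-yl]-6-methylheptyl]oxy}dimethylsilane F5. Asymmetric hydrogenation of the trisubstituted styrene-type alkene then gives 25. The catalyst is [Ir(cod){2-[2-(diphenylphosphino)phenyl]-4-tert-butyl-4,5-dihydrooxazole}][B(C6H3(CF3)2)4] under H2 in CH2Cl2, with the ligand antipode that adds hydrogen to the C4 face cis to the C1 substituent.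

Step 21 (BBr3 deprotection). During the time needed to cleave the hindered C5 methyl ether, the C12 acetate may be lost or the C17 borate ester may be converted into a bromide. The fallback exchanges the methyl ethers for acid-labile acetals before the acetate exists, so the last step needs no Lewis acid. It sets out from 25 and returns at 31. NaSEt in DMF at 130 °C should cleave both aryl methyl ethers (alkyl silyl and tert-butyl ethers are not attacked by thiolate) to (5S,8R)-5-[(2S,6S)-7-(tert-butoxy)-1-(tert-butyldimethylsilyloxy)-6-methylheptan-2-yl]-8-methyl-5,6,7,8-tetrahydronaphthalene-1,2-diol F6. MOMCl/i-Pr2NEt gives tert-butyl{[(2S,6S)-2-[(1S,4R)-5,6-bis(methoxymethoxy)-4-methyl-1,2,3,4-tetrahydronaphthalen-1-yl]-7-(tert-butoxy)-6-methylheptyl]oxy}dimethylsilane F7. The OMOM group directs lithiation to C7, and n-BuLi then CO2 gives (5R,8S)-8-[(2S,6S)-7-(tert-butoxy)-1-(tert-butyldimethylsilyloxy)-6-methylheptan-2-yl]-3,4-bis(methoxymethoxy)-5-methyl-5,6,7,8-tetrahydronaphthalene-2-carboxylic acid F8. Bu4NF gives (5R,8S)-8-[(2S,6S)-7-(tert-butoxy)-1-hydroxy-6-methylheptan-2-yl]-3,4-bis(methoxymethoxy)-5-methyl-5,6,7,8-tetrahydronaphthalene-2-carboxylic acid F9. Ac2O/pyridine gives (5R,8S)-8-[(2S,6S)-1-acetoxy-7-(tert-butoxy)-6-methylheptan-2-yl]-3,4-bis(methoxymethoxy)-5-methyl-5,6,7,8-tetrahydronaphthalene-2-carboxylic acid F10. CF3CO2H in CH2Cl2 at 0 °C then removes both acetals and the tert-butyl ether to give 31.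

**Further compounds**

F1 | step 4 | (E)-3-(2-bromo-3,4-dimethoxyphenyl)prop-2-enal | O=C/C=C/c1ccc(OC)c(OC)c1Br
F2 | step 4 | (1S,6S)-6-(2-bromo-3,4-dimethoxyphenyl)-4-(triisopropylsilyloxy)cyclohex-3-ene-1-carbaldehyde | O=C[C@H]1CC=C(O[Si](C(C)C)(C(C)C)C(C)C)C[C@@H]1c1ccc(OC)c(OC)c1Br
F3 | step 17 | (3S,4S,8S)-3-(2-acetyl-3,4-dimethoxyphenyl)-9-(tert-butoxy)-4-[(tert-butyldimethylsilyloxy)methyl]-8-methylnonan-1-ol | OCC[C@H](c1ccc(OC)c(OC)c1C(C)=O)[C@@H](CO[Si](C)(C)C(C)(C)C)CCC[C@H](C)COC(C)(C)C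
F4 | step 17 | (3S,4S,8S)-3-(2-acetyl-3,4-dimethoxyphenyl)-9-(tert-butoxy)-4-[(tert-butyldimethylsilyloxy)methyl]-8-methylnonanal | O=CC[C@H](c1ccc(OC)c(OC)c1C(C)=O)[C@@H](CO[Si](C)(C)C(C)(C)C)CCC[C@H](C)COC(C)(C)C
F5 | step 17 | tert-butyl{[(2S,6S)-7-(tert-butoxy)-2-[(1S)-5,6-dimethoxy-4-methyl-1,2-dihydronaphthalen-1-yl]-6-methylheptyl]oxy}dimethylsilane | CC(C)(C)[Si](C)(C)OC[C@@H](CCC[C@H](C)COC(C)(C)C)[C@@H]1CC=C(C)c2c1ccc(OC)c2OC
F6 | step 21 | (5S,8R)-5-[(2S,6S)-7-(tert-butoxy)-1-(tert-butyldimethylsilyloxy)-6-methylheptan-2-yl]-8-methyl-5,6,7,8-tetrahydronaphthalene-1,2-diol | CC(C)(C)[Si](C)(C)OC[C@@H](CCC[C@H](C)COC(C)(C)C)[C@@H]1CC[C@@H](C)c2c1ccc(O)c2O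
F7 | step 21 | tert-butyl{[(2S,6S)-2-[(1S,4R)-5,6-bis(methoxymethoxy)-4-methyl-1,2,3,4-tetrahydronaphthalen-1-yl]-7-(tert-butoxy)-6-methylheptyl]oxy}dimethylsilane | CC(C)(C)[Si](C)(C)OC[C@@H](CCC[C@H](C)COC(C)(C)C)[C@@H]1CC[C@@H](C)c2c1ccc(OCOC)c2OCOC
F8 | step 21 | (5R,8S)-8-[(2S,6S)-7-(tert-butoxy)-1-(tert-butyldimethylsilyloxy)-6-methylheptan-2-yl]-3,4-bis(methoxymethoxy)-5-methyl-5,6,7,8-tetrahydronaphthalene-2-carboxylic acid | CC(C)(C)[Si](C)(C)OC[C@@H](CCC[C@H](C)COC(C)(C)C)[C@@H]1CC[C@@H](C)c2c1cc(C(=O)O)c(OCOC)c2OCOC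
F9 | step 21 | (5R,8S)-8-[(2S,6S)-7-(tert-butoxy)-1-hydroxy-6-methylheptan-2-yl]-3,4-bis(methoxymethoxy)-5-methyl-5,6,7,8-tetrahydronaphthalene-2-carboxylic acid | OC[C@@H](CCC[C@H](C)COC(C)(C)C)[C@@H]1CC[C@@H](C)c2c1cc(C(=O)O)c(OCOC)c2OCOC
F10 | step 21 | (5R,8S)-8-[(2S,6S)-1-acetoxy-7-(tert-butoxy)-6-methylheptan-2-yl]-3,4-bis(methoxymethoxy)-5-methyl-5,6,7,8-tetrahydronaphthalene-2-carboxylic acid | CC(=O)OC[C@@H](CCC[C@H](C)COC(C)(C)C)[C@@H]1CC[C@@H](C)c2c1cc(C(=O)O)c(OCOC)c2OCOC
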